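**Plan**
1. Retrosynthesis first removes the two late ether cleavages (the O5–CH3 bond, then the 4'-O–CH2OCH3 acetal), then cuts ring C once through O1–C8a and C4–C4a.
2. That double cut is possible because ring C is fused to ring A through the neighbouring carbons C8a (bearing O1) and C4a (bearing the C4 carbonyl). The pair C4a/C8a is therefore an aryne, polarised by the C5 oxygen next to C4a, and C5–C8 are all substituted already.
3. The partners are a fully substituted ortho-silylaryl triflate of ring A and the O1–C2–C3–C4 chain, carried with ring B as an (S)-β-silyloxy methyl ester.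
4. Forward: ring A is completed first (carbamate-directed silylation and prenylation of 3,4,5-trimethoxyphenol in one flask, then carbamate-to-triflate exchange). The ring B arm comes from 4-hydroxyacetophenone, ring C closes last in the annulation, and acid followed by MgI2·OEt2 frees the two phenols.
5. The only stereocentre, C2, is set as the (S) carbinol by asymmetric transfer hydrogenation of a β-keto ester and is carried through, because its C–O bond is never broken.

Key step: step 8

Remark: ring A carbons carry flavanone locants (C4a, C5–C8, C8a) at every stage, and prenyl means 3-methylbut-2-en-1-yl. 4-(Methoxymethoxy)benzaldehyde, used only in a fallback, is taken to be purchasable.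

**Route**

Step 1
Reactants: 1 3,4,5-trimethoxyphenol
Product: 2 3,4,5-trimethoxyphenyl N-isopropylcarbamate
Conditions: i-PrNCO, Et3N (cat.), CH2Cl2, rt
Reagents that add atoms: isopropyl isocyanate, CC(C)N=C=O
Why: Base-catalysed addition of the phenol to the isocyanate (carbamoylation) should give the N-isopropyl carbamate, a strong ortho-directing group that can later be removed without acid.

Step 2
Reactants: 2 3,4,5-trimethoxyphenyl N-isopropylcarbamate; 3 prenyl bromide
Product: 10 3,4,5-trimethoxy-2-(3-methylbut-2-en-1-yl)-6-(trimethylsilyl)phenyl N-isopropylcarbamate, via N-silyl carbamate 4 (not isolated), via aryllithium 5 (not isolated), via N-silyl arylsilane 6 (not isolated), via silylated aryllithium 7 (not isolated), via arylcopper 8 (not isolated), via N-silyl prenylarene 9 (not isolated)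
Conditions: TBSOTf, TMEDA, Et2O, 0 °C → rt; n-BuLi, TMEDA, −78 °C; TMSCl (1.1 equiv), −78 °C → rt; n-BuLi, TMEDA, −78 °C; CuBr·SMe2, THF, −78 °C; 3, −78 → 0 °C; aq NH4Cl, then aq NaHSO4
Reagents that add atoms: chlorotrimethylsilane, C[Si](C)(C)Cl
Why: Two successive directed ortho-metalations of the carbamate, N-silylated once in the flask, should first place lithium between the carbamate and a methoxy group (the two ortho sites are equivalent by symmetry) for the TMSCl quench and then, with the N–Si bond still in place, at the last ring C–H for transmetalation to copper (which holds back carbamoyl migration) and allylic substitution at the primary carbon of prenyl bromide, silicon going in first so that no benzylic–allylic CH2 is present during a lithiation and the N–Si bond being hydrolysed only in the final work-up.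

Step 3
Reactants: 10 3,4,5-trimethoxy-2-(3-methylbut-2-en-1-yl)-6-(trimethylsilyl)phenyl N-isopropylcarbamate
Product: 12 3,4,5-trimethoxy-2-(3-methylbut-2-en-1-yl)-6-(trimethylsilyl)phenyl trifluoromethanesulfonate, via silylphenol 11 (not isolated)
Conditions: Et2NH, DBU, MeCN, 40 °C; then PhNTf2, rt
Reagents that add atoms: N-phenylbis(trifluoromethanesulfonimide), O=S(=O)(N(c1ccccc1)S(=O)(=O)C(F)(F)F)C(F)(F)F
Why: E1cB cleavage of the N–H carbamate (isopropyl isocyanate is expelled and scavenged by diethylamine) frees the hindered phenoxide without acid, so the aryl–silicon bond and the prenyl alkene are spared, and O-sulfonylation in the same pot gives the ortho-silylaryl triflate.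

Step 4
Reactants: 13 4-hydroxyacetophenone
Product: 14 4-(methoxymethoxy)acetophenone
Conditions: MOMCl, i-Pr2NEt, CH2Cl2, 0 °C → rt
Reagents that add atoms: chloromethyl methyl ether, COCCl
Why: Williamson-type O-alkylation gives the MOM ether, which is inert to fluoride, alkoxide and aryl anions in step 8 and is removed by mild acid afterwards.

Step 5
Reactants: 14 4-(methoxymethoxy)acetophenone
Product: 15 methyl 3-[4-(methoxymethoxy)phenyl]-3-oxopropanoate
Conditions: NaH, (MeO)2CO, THF, reflux; cold 1 M HCl
Reagents that add atoms: dimethyl carbonate, COC(=O)OC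
Why: Crossed Claisen condensation of the ketone enolate with dimethyl carbonate (C-carbomethoxylation) is driven to completion by deprotonation of the β-keto ester formed.

Step 6
Reactants: 15 methyl 3-[4-(methoxymethoxy)phenyl]-3-oxopropanoate
Product: 16 methyl (3S)-3-hydroxy-3-[4-(methoxymethoxy)phenyl]propanoate
Conditions: RuCl[(S,S)-TsDPEN](p-cymene) (1 mol %), HCO2H–Et3N (5:2), CH2Cl2, 30 °C
Reagents that add atoms: none
Why: Noyori asymmetric transfer hydrogenation, in which the hydride formed from RuCl[(S,S)-TsDPEN](p-cymene) attacks the aryl ketone face fixed by the CH–π contact between p-cymene and the aryl ring, should give the (S) carbinol, as it does for aryl ketones with a CH2 group on the other side.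

Step 7
Reactants: 16 methyl (3S)-3-hydroxy-3-[4-(methoxymethoxy)phenyl]propanoate
Product: 17 methyl (3S)-3-[4-(methoxymethoxy)phenyl]-3-(trimethylsilyloxy)propanoate
Conditions: TMSCl, imidazole, CH2Cl2, 0 °C → rt
Reagents that add atoms: chlorotrimethylsilane, C[Si](C)(C)Cl
Why: Routine O-silylation removes the only O–H group from the annulation partner and turns the carbinol into an alkoxide that fluoride can release without a proton source.

Step 8
Reactants: 12 3,4,5-trimethoxy-2-(3-methylbut-2-en-1-yl)-6-(trimethylsilyl)phenyl trifluoromethanesulfonate; 17 methyl (3S)-3-[4-(methoxymethoxy)phenyl]-3-(trimethylsilyloxy)propanoate (slight excess)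
Product: 21 (2S)-5,6,7-trimethoxy-4'-(methoxymethoxy)-8-(3-methylbut-2-en-1-yl)flavanone, via aryne 18 (not isolated), via cesium alkoxide 19 (not isolated), via aryl carbanion 20 (not isolated)
Conditions: CsF, 18-crown-6, THF, 0 °C → rt; pH 7 buffer
Reagents that add atoms: none
Why: Proposed new method: fluoride removes the aryl silyl group of 12 with loss of triflate to unmask aryne 18 across C4a–C8a and, together with the methoxide released later, desilylates 17 to the proton-free alkoxide 19, whose oxygen adds to C8a; the C4a carbanion 20 then attacks the ester carbonyl in a 6-exo-trig acyl substitution that closes ring C and expels methoxide, which is trapped as MeOSiMe3 by silyl transfer from the next molecule of 17. The closest known reactions are the fluoride-triggered annulation of arynes with methyl salicylates to xanthones, the insertion of arynes into the C–O bond of carboxylic acids and the O-arylation of aliphatic alcohols by arynes; an aliphatic β-oxido ester as the partner is new. No stereocentre is created, and because the C2–O bond of the carbinol is never broken the (S) configuration from step 6 should appear unchanged as (2S) in 21. The step needs oxygen to add at C8a and not at C4a, which the inductively withdrawing C5 methoxy group secures by stabilising negative charge at C4a (the usual bias of 3-alkoxyarynes, opposed here only by the weak steric effect of the C8 prenyl group). It also needs acyl capture to outrun protonation of 20, which is secured by the absence of any O–H donor (silyl ether in place of the free alcohol, THF in place of MeCN). Since every other ring A carbon is substituted the aryne can form only at C4a–C8a, and slow heterogeneous fluoride release, low temperature and a buffered quench should protect the prenyl alkene, the MOM ether and the base-sensitive flavanone from retro-oxa-Michael opening.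

Step 9
Reactants: 21 (2S)-5,6,7-trimethoxy-4'-(methoxymethoxy)-8-(3-methylbut-2-en-1-yl)flavanone
Product: 22 (2S)-4'-hydroxy-5,6,7-trimethoxy-8-(3-methylbut-2-en-1-yl)flavanone
Conditions: HCl (0.5 M), MeOH, rt
Reagents that add atoms: none
Why: Acid-catalysed acetal exchange with methanol should free the 4'-phenol, while dilute acid at room temperature is expected to leave the trisubstituted alkene and the C2–O1 bond alone.

Step 10
Reactants: 22 (2S)-4'-hydroxy-5,6,7-trimethoxy-8-(3-methylbut-2-en-1-yl)flavanone
Product: 23 (2S)-5-hydroxy-2-(4-hydroxyphenyl)-6,7-dimethoxy-8-(3-methylbut-2-en-1-yl)chroman-4-one (CNP0104932.1)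
Conditions: MgI2·OEt2, THF, 55 °C; 0.1 M HCl
Reagents that add atoms: none
Why: Chelation-controlled ether cleavage, in which magnesium bridges the C4 carbonyl and O5 and iodide removes that methyl group by SN2, should leave the C6 and C7 methyl ethers and the prenyl group untouched, as is typical for 5-methoxy-8-prenylflavanones.

**Compound list**

1 | 3,4,5-trimethoxyphenol | COc1cc(O)cc(OC)c1OC | starting material
2 | 3,4,5-trimethoxyphenyl N-isopropylcarbamate | COc1cc(OC(=O)NC(C)C)cc(OC)c1OC | intermediate
3 | prenyl bromide (1-bromo-3-methylbut-2-ene) | CC(C)=CCBr | starting material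
4 | 3,4,5-trimethoxyphenyl N-(tert-butyldimethylsilyl)-N-isopropylcarbamate | COc1cc(OC(=O)N(C(C)C)[Si](C)(C)C(C)(C)C)cc(OC)c1OC | intermediate (not isolated)
5 | 2-lithio derivative of 4 | COc1cc(OC(=O)N(C(C)C)[Si](C)(C)C(C)(C)C)c([Li])c(OC)c1OC | intermediate (not isolated)
6 | 3,4,5-trimethoxy-2-(trimethylsilyl)phenyl N-(tert-butyldimethylsilyl)-N-isopropylcarbamate | COc1cc(OC(=O)N(C(C)C)[Si](C)(C)C(C)(C)C)c([Si](C)(C)C)c(OC)c1OC | intermediate (not isolated)
7 | 6-lithio derivative of 6 | COc1c([Li])c(OC(=O)N(C(C)C)[Si](C)(C)C(C)(C)C)c([Si](C)(C)C)c(OC)c1OC | intermediate (not isolated)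
8 | arylcopper formed from 7 | COc1c([Cu])c(OC(=O)N(C(C)C)[Si](C)(C)C(C)(C)C)c([Si](C)(C)C)c(OC)c1OC | intermediate (not isolated)
9 | 3,4,5-trimethoxy-2-(3-methylbut-2-en-1-yl)-6-(trimethylsilyl)phenyl N-(tert-butyldimethylsilyl)-N-isopropylcarbamate | COc1c(CC=C(C)C)c(OC(=O)N(C(C)C)[Si](C)(C)C(C)(C)C)c([Si](C)(C)C)c(OC)c1OC | intermediate (not isolated)
10 | 3,4,5-trimethoxy-2-(3-methylbut-2-en-1-yl)-6-(trimethylsilyl)phenyl N-isopropylcarbamate | COc1c(CC=C(C)C)c(OC(=O)NC(C)C)c([Si](C)(C)C)c(OC)c1OC | intermediate
11 | 3,4,5-trimethoxy-2-(3-methylbut-2-en-1-yl)-6-(trimethylsilyl)phenol (present as its DBU salt) | COc1c(CC=C(C)C)c(O)c([Si](C)(C)C)c(OC)c1OC | intermediate (not isolated)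
12 | 3,4,5-trimethoxy-2-(3-methylbut-2-en-1-yl)-6-(trimethylsilyl)phenyl trifluoromethanesulfonate | COc1c(OC)c([Si](C)(C)C)c(OS(=O)(=O)C(F)(F)F)c(CC=C(C)C)c1OC | intermediate
13 | 4-hydroxyacetophenone | CC(=O)c1ccc(O)cc1 | starting material
14 | 4-(methoxymethoxy)acetophenone | CC(=O)c1ccc(OCOC)cc1 | intermediate
15 | methyl 3-[4-(methoxymethoxy)phenyl]-3-oxopropanoate | COC(=O)CC(=O)c1ccc(OCOC)cc1 | intermediate
16 | methyl (3S)-3-hydroxy-3-[4-(methoxymethoxy)phenyl]propanoate | COC(=O)C[C@H](O)c1ccc(OCOC)cc1 | intermediate
17 | methyl (3S)-3-[4-(methoxymethoxy)phenyl]-3-(trimethylsilyloxy)propanoate | COC(=O)C[C@H](O[Si](C)(C)C)c1ccc(OCOC)cc1 | intermediate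
18 | 3,4,5-trimethoxy-6-(3-methylbut-2-en-1-yl)benzyne (triple bond C4a–C8a) | COC1=C(OC)C(OC)=C(CC=C(C)C)C#C1 | intermediate (not isolated)
19 | cesium (1S)-3-methoxy-1-[4-(methoxymethoxy)phenyl]-3-oxopropan-1-olate | [Cs+].COC(=O)C[C@H]([O-])c1ccc(OCOC)cc1 | intermediate (not isolated)
20 | cesium salt of the C4a carbanion of methyl (3S)-3-[4-(methoxymethoxy)phenyl]-3-[3,4,5-trimethoxy-2-(3-methylbut-2-en-1-yl)phenoxy]propanoate | [Cs+].COC(=O)C[C@H](Oc1[c-]c(OC)c(OC)c(OC)c1CC=C(C)C)c1ccc(OCOC)cc1 | intermediate (not isolated)
21 | (2S)-5,6,7-trimethoxy-4'-(methoxymethoxy)-8-(3-methylbut-2-en-1-yl)flavanone | COc1c(OC)c2c(c(CC=C(C)C)c1OC)O[C@H](c1ccc(OCOC)cc1)CC2=O | intermediate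
22 | (2S)-4'-hydroxy-5,6,7-trimethoxy-8-(3-methylbut-2-en-1-yl)flavanone | COc1c(OC)c2c(c(CC=C(C)C)c1OC)O[C@H](c1ccc(O)cc1)CC2=O | intermediate
23 | (2S)-5-hydroxy-2-(4-hydroxyphenyl)-6,7-dimethoxy-8-(3-methylbut-2-en-1-yl)chroman-4-one | COc1c(O)c2c(c(CC=C(C)C)c1OC)O[C@H](c1ccc(O)cc1)CC2=O | target

**Count**

Total steps: 10. Longest linear sequence: 7 steps (steps 4–7, then 8–10; the ring A arm, steps 1–3, joins at step 8).

**Steps most likely to fail**

Step 8 (proposed new method). Four things may go wrong. Alkoxide 19 may undergo retro-aldol fragmentation, which would also scramble its stereocentre, or β-elimination, before it meets the aryne. Carbanion 20 may be protonated or silylated before it reaches the ester. Oxygen may add at C4a because C8a is flanked by the prenyl group. The product may reopen to the chalcone in the basic medium, eroding the configuration at C2.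

The fallback uses known chemistry, sets out from 12 and returns at 21. Knoevenagel–Doebner condensation of 4-(methoxymethoxy)benzaldehyde with malonic acid (pyridine, piperidine, 90 °C) should give (E)-3-[4-(methoxymethoxy)phenyl]prop-2-enoic acid F1. Heating 12 with F1 and CsF in THF at 125 °C in a sealed tube should generate aryne 18, whose known insertion into the C–O bond of a carboxylic acid (carboxylate addition at C8a, acyl shift to C4a) leads to (E)-1-[2-hydroxy-4,5,6-trimethoxy-3-(3-methylbut-2-en-1-yl)phenyl]-3-[4-(methoxymethoxy)phenyl]prop-2-en-1-one F2. This chalcone closes under the same conditions by oxa-Michael addition to racemic 5,6,7-trimethoxy-4'-(methoxymethoxy)-8-(3-methylbut-2-en-1-yl)flavanone F3. Kinetic resolution by asymmetric transfer hydrogenation with RuCl[(R,R)-TsDPEN](p-cymene) and HCO2H–Et3N is expected to reduce the (2R) ketone faster, to (2R,4R)-5,6,7-trimethoxy-4'-(methoxymethoxy)-8-(3-methylbut-2-en-1-yl)flavan-4-ol F4. Chromatography then leaves (2S)-21. In this variant ring C closes by conjugate addition and the configuration comes from resolution.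

Step 2. The first aryllithium may not be silylated completely before the second charge of n-BuLi arrives, deprotonation of the last, crowded ring C–H may be incomplete, the carbamoyl group may migrate to carbon when an aryllithium warms (anionic Fries shift), and the copper-mediated coupling may proceed partly with allylic transposition.

The fallback sets out from 2 and returns at 11, replacing the second metalation and the organometallic C–C coupling by a sigmatropic shift. The sequence of step 2 is ended after the TMSCl quench, at the stage of 6, and aqueous NaHSO4 work-up should give 3,4,5-trimethoxy-2-(trimethylsilyl)phenyl N-isopropylcarbamate F5. Carbamate cleavage (Et2NH, DBU, MeCN, 40 °C) should give 3,4,5-trimethoxy-2-(trimethylsilyl)phenol F6. O-Allylation with tert-butyl 2-methylbut-3-en-2-yl carbonate and Pd(PPh3)4 (THF, 0 °C) should give 3,4,5-trimethoxy-1-(2-methylbut-3-en-2-yloxy)-2-(trimethylsilyl)benzene F7. Aromatic Claisen rearrangement (Eu(fod)3 cat., CHCl3, 60 °C) moves the allyl unit with transposition to the only free ortho carbon and gives 11, which is sulfonylated with PhNTf2 and DBU as in the second stage of step 3 to reach 12.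

Step 10. Ether cleavage may continue at the C6 methyl ether once O5 is magnesiated, and prolonged heating of the chelate formed with MgI2 may open ring C reversibly to the chalcone, lowering the optical purity.

The fallback sets out from 21 and returns at 23, so that 22 is skipped and both unmaskings are merged into one cold operation. BCl3 in CH2Cl2 at −78 → −20 °C is known to cleave a methyl ether peri to a carbonyl through a boron chelate and to cleave MOM ethers. Aqueous NaHCO3 work-up should then release 23 directly without any heating of the free flavanone. No compound outside the list is made (F0).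

**Further compounds**

F1 | step 8 | (E)-3-[4-(methoxymethoxy)phenyl]prop-2-enoic acid | COCOc1ccc(/C=C/C(=O)O)cc1
F2 | step 8 | (E)-1-[2-hydroxy-4,5,6-trimethoxy-3-(3-methylbut-2-en-1-yl)phenyl]-3-[4-(methoxymethoxy)phenyl]prop-2-en-1-one | COCOc1ccc(/C=C/C(=O)c2c(O)c(CC=C(C)C)c(OC)c(OC)c2OC)cc1
F3 | step 8 | racemic 5,6,7-trimethoxy-4'-(methoxymethoxy)-8-(3-methylbut-2-en-1-yl)flavanone | COc1c(OC)c2c(c(CC=C(C)C)c1OC)OC(c1ccc(OCOC)cc1)CC2=O
F4 | step 8 | (2R,4R)-5,6,7-trimethoxy-4'-(methoxymethoxy)-8-(3-methylbut-2-en-1-yl)flavan-4-ol | COc1c(OC)c2c(c(CC=C(C)C)c1OC)O[C@@H](c1ccc(OCOC)cc1)C[C@H]2O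
F5 | step 2 | 3,4,5-trimethoxy-2-(trimethylsilyl)phenyl N-isopropylcarbamate | COc1cc(OC(=O)NC(C)C)c([Si](C)(C)C)c(OC)c1OC
F6 | step 2 | 3,4,5-trimethoxy-2-(trimethylsilyl)phenol | COc1cc(O)c([Si](C)(C)C)c(OC)c1OC
F7 | step 2 | 3,4,5-trimethoxy-1-(2-methylbut-3-en-2-yloxy)-2-(trimethylsilyl)benzene | COc1cc(OC(C)(C)C=C)c([Si](C)(C)C)c(OC)c1OC
F0 | step 10 | none | none
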